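**Plan**

1. Numbering used here: tetronic acid ring O1, C2 (lactone C=O), C3 (C–CH3), C4 (C–OH), C5; chain C6 (=CH), C7 (stereocentre), C8–C10, C11=C12(CH3), C13, C14; furan ring A (2,4-disubstituted) and furan ring B (3-substituted).
2. The tetronic acid is cut across the ring at O1–C5 and C3–C4. O1 and the exocyclic C5=C6 bond form a Z-enol ester, which is the adduct of a carboxylate to a C5≡C6 alkyne, and C3–C4 joins a propionate α-carbon to an acyl carbon. The ring is therefore the 5-exo-dig cycloisomer of a 2-methyl-3-oxoalk-4-ynoic acid, assembled in one flask from the full-length 2-ynoyl chloride and a propionate ketene bis-silyl acetal.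
3. Further cuts: C4–C5 (CO2 onto a terminal alkyne), C5≡C6 (one-carbon homologation of the C6 aldehyde), C10–C11 (B-alkyl Suzuki), C12–CH3 and C11–I (methylalumination/iodination), C14–ring A (Negishi), and the CH2 bridge between rings A and B (furyllithium addition, then deoxygenation).
4. Forward: both furans are bought as rings and joined first; the chain grows from ring A to the (E)-vinyl iodide; the C6–C10 piece is coupled on; the ynoic acid is made; the tetronic acid ring is formed last.
5. Stereochemistry: C7 (S) from an Evans allylation with the (R)-4-benzyl auxiliary; C11=C12 (E) from syn-carboalumination; C5=C6 (Z) from anti-addition of carboxylate and silver across the alkyne, then protodemetalation with retention.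

Key step: step 16

Remark: the target is drawn as its 4-hydroxy (enol) tautomer; C3 of the open-chain β-keto ester and acid (28, 29) is enolisable and is left undefined.

**Route**

Step 1
Reactants: 1 3-bromofuran; 2 4-bromofuran-2-carbaldehyde
Product: 4 (4-bromofuran-2-yl)(furan-3-yl)methanol (racemic), via furan-3-yllithium 3 (not isolated)
Conditions: n-BuLi (1.0 equiv), THF, −78 °C, 20 min; then 2, −78 °C; H2O quench
Reagents that add atoms: none
Why: Bromine–lithium exchange at −78 °C should give the 3-lithiofuran without migration to C2, and its 1,2-addition to the aldehyde (organolithium addition) should outrun exchange at the C–Br bond of 2; the carbinol centre forms racemic and is removed in step 2.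

Step 2
Reactants: 4 (4-bromofuran-2-yl)(furan-3-yl)methanol
Product: 5 4-bromo-2-(furan-3-ylmethyl)furan
Conditions: Et3SiH (3 equiv), CF3CO2H (2 equiv), CH2Cl2 (dilute), −20 → 0 °C
Reagents that add atoms: none
Why: Ionic hydrogenation: the carbocation flanked by two furans ionises readily and should be captured by silane hydride faster than it alkylates another furan when the silane is in excess.

Step 3
Reactants: 5 4-bromo-2-(furan-3-ylmethyl)furan; 6 (4-bromobut-1-yn-1-yl)trimethylsilane
Product: 8 {4-[5-(furan-3-ylmethyl)furan-3-yl]but-1-yn-1-yl}trimethylsilane, via alkylzinc bromide 7 (not isolated)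
Conditions: 6, Zn dust (activated by BrCH2CH2Br and Me3SiCl), LiCl, THF, 40 °C; then 5, Pd(OAc)2 (2 mol %), SPhos (4 mol %), THF, 25 → 50 °C
Reagents that add atoms: none
Why: LiCl-assisted zinc insertion followed by Negishi sp3–sp2 cross-coupling; the bulky electron-rich biarylphosphine should speed oxidative addition into the electron-rich bromofuran and reductive elimination ahead of β-hydride elimination, and the silyl cap keeps the alkyne C–H away from the organozinc.

Step 4
Reactants: 8 {4-[5-(furan-3-ylmethyl)furan-3-yl]but-1-yn-1-yl}trimethylsilane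
Product: 9 4-(but-3-yn-1-yl)-2-(furan-3-ylmethyl)furan
Conditions: K2CO3 (0.2 equiv), MeOH, 25 °C
Reagents that add atoms: none
Why: Base-catalysed methanolysis of the alkynyl C–Si bond (protodesilylation) should free the terminal alkyne; nothing else in 8 reacts with methoxide.

Step 5
Reactants: 9 4-(but-3-yn-1-yl)-2-(furan-3-ylmethyl)furan
Product: 11 2-(furan-3-ylmethyl)-4-[(3E)-4-iodo-3-methylbut-3-en-1-yl]furan, via alkenylalane 10 (not isolated)
Conditions: AlMe3 (2.5 equiv), Cp2ZrCl2 (0.25 equiv), CH2Cl2, 0 → 25 °C; then I2, THF, −30 °C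
Reagents that add atoms: trimethylaluminium, C[Al](C)C; iodine, [I][I]
Why: Zirconium-catalysed carboalumination (Negishi methylalumination) adds CH3 and Al syn across the terminal alkyne with Al at the terminus, so iodinolysis with retention should give the (E)-2-methyl-1-iodoalkene.

Step 6
Reactants: 12 (R)-4-benzyl-3-propionyloxazolidin-2-one
Product: 14 (R)-4-benzyl-3-[(S)-2-methylpent-4-enoyl]oxazolidin-2-one, via sodium enolate 13 (not isolated)
Conditions: NaN(SiMe3)2 (1.1 equiv), THF, −78 °C; allyl bromide (3 equiv), −78 → −40 °C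
Reagents that add atoms: allyl bromide, C=CCBr
Why: Evans asymmetric alkylation: the chelated (Z)-enolate is attacked by allyl bromide on the face opposite the benzyl group, which with the (R)-auxiliary should set the α-carbon (later C7) as S.

Step 7
Reactants: 14 (R)-4-benzyl-3-[(S)-2-methylpent-4-enoyl]oxazolidin-2-one
Product: 15 (S)-2-methylpent-4-en-1-ol
Conditions: LiBH4, H2O (1 equiv), Et2O, 0 °C
Reagents that add atoms: none
Why: Reductive cleavage of the N-acyl oxazolidinone by borohydride should give the primary alcohol without touching the α-stereocentre or the alkene, and returns the auxiliary.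

Step 8
Reactants: 15 (S)-2-methylpent-4-en-1-ol
Product: 16 tert-butyldimethyl{[(2S)-2-methylpent-4-en-1-yl]oxy}silane
Conditions: TBSCl, imidazole, CH2Cl2, 25 °C
Reagents that add atoms: tert-butyldimethylsilyl chloride, CC(C)(C)[Si](C)(C)Cl
Why: Imidazole-promoted silyl ether formation masks the O–H before hydroboration and makes the small fragment less volatile.

Step 9
Reactants: 16 tert-butyldimethyl{[(2S)-2-methylpent-4-en-1-yl]oxy}silane; 11 2-(furan-3-ylmethyl)-4-[(3E)-4-iodo-3-methylbut-3-en-1-yl]furan
Product: 18 tert-butyl{[(2S,6E)-9-[5-(furan-3-ylmethyl)furan-3-yl]-2,7-dimethylnon-6-en-1-yl]oxy}dimethylsilane, via alkyl-9-BBN borane 17 (not isolated)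
Conditions: 16, 9-BBN (1.2 equiv), THF, 25 °C; then H2O, 11, PdCl2(dppf) (5 mol %), AsPh3 (10 mol %), Cs2CO3, DMF/THF/H2O, 25 °C
Reagents that add atoms: none
Why: Anti-Markovnikov hydroboration of the only alkene of 16, then B-alkyl Suzuki–Miyaura coupling, should join C10 to C11 with retention of the (E)-iodoalkene geometry; the C7 centre is remote and untouched.

Step 10
Reactants: 18 tert-butyl{[(2S,6E)-9-[5-(furan-3-ylmethyl)furan-3-yl]-2,7-dimethylnon-6-en-1-yl]oxy}dimethylsilane
Product: 19 (2S,6E)-9-[5-(furan-3-ylmethyl)furan-3-yl]-2,7-dimethylnon-6-en-1-ol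
Conditions: Bu4NF, THF, 0 → 25 °C
Reagents that add atoms: none
Why: Fluoride-induced Si–O cleavage (desilylation) leaves furans and alkenes alone.

Step 11
Reactants: 19 (2S,6E)-9-[5-(furan-3-ylmethyl)furan-3-yl]-2,7-dimethylnon-6-en-1-ol
Product: 20 (2S,6E)-9-[5-(furan-3-ylmethyl)furan-3-yl]-2,7-dimethylnon-6-enal
Conditions: Dess–Martin periodinane, NaHCO3, CH2Cl2, 0 → 25 °C; used at once
Reagents that add atoms: none
Why: Dess–Martin oxidation under bicarbonate buffer should give the α-branched aldehyde without over-oxidation or enolisation and does not attack furans.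

Step 12
Reactants: 20 (2S,6E)-9-[5-(furan-3-ylmethyl)furan-3-yl]-2,7-dimethylnon-6-enal
Product: 21 2-(furan-3-ylmethyl)-4-[(3E,8S)-3,8-dimethyldec-3-en-9-yn-1-yl]furan
Conditions: dimethyl (1-diazo-2-oxopropyl)phosphonate, K2CO3, MeOH, 0 → 25 °C
Reagents that add atoms: dimethyl (1-diazo-2-oxopropyl)phosphonate, CC(=O)C(=[N+]=[N-])P(=O)(OC)OC
Why: Seyferth–Gilbert homologation in the Ohira–Bestmann form: the diazomethylphosphonate anion adds to the aldehyde, and loss of phosphate and N2 with a 1,2-hydride shift should give the alkyne under base mild enough to keep the α-centre intact.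

Step 13
Reactants: 21 2-(furan-3-ylmethyl)-4-[(3E,8S)-3,8-dimethyldec-3-en-9-yn-1-yl]furan
Product: 23 (4S,8E)-11-[5-(furan-3-ylmethyl)furan-3-yl]-4,9-dimethylundec-8-en-2-ynoic acid, via lithium acetylide 22 (not isolated)
Conditions: n-BuLi (1.05 equiv), THF, −78 °C; CO2 (dry gas), −78 → 0 °C; cold 0.5 M HCl to pH 3
Reagents that add atoms: carbon dioxide, O=C=O
Why: Selective deprotonation of the sp C–H (far more acidic than any furan C–H or the bis-furyl CH2) and carboxylation of the lithium acetylide should set the C4–C5 bond.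

Step 14
Reactants: 23 (4S,8E)-11-[5-(furan-3-ylmethyl)furan-3-yl]-4,9-dimethylundec-8-en-2-ynoic acid
Product: 24 (4S,8E)-11-[5-(furan-3-ylmethyl)furan-3-yl]-4,9-dimethylundec-8-en-2-ynoyl chloride
Conditions: 1-chloro-N,N,2-trimethylprop-1-en-1-amine (1.1 equiv), CH2Cl2, 0 → 25 °C; concentrate, use crude
Reagents that add atoms: 1-chloro-N,N,2-trimethylprop-1-en-1-amine, CC(C)=C(Cl)N(C)C
Why: Acid chloride formation with an α-chloroenamine (Ghosez reagent) is neutral and releases no HCl, which spares the acid-sensitive furans and avoids hydrochlorination of the ynoic acid.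

Step 15
Reactants: 25 trimethylsilyl propanoate
Product: 27 1,1-bis(trimethylsilyloxy)prop-1-ene, via lithium enolate 26 (not isolated)
Conditions: LiN(iPr)2 (1.05 equiv), THF, −78 °C; Me3SiCl (1.2 equiv), −78 → 25 °C; filter from pentane, distil
Reagents that add atoms: chlorotrimethylsilane, C[Si](C)(C)Cl
Why: Kinetic enolisation of the silyl ester and O-silylation of the enolate (silyl ketene acetal formation) should give a propionate α-carbon nucleophile whose two oxygens are already in place.

Step 16
Reactants: 24 (4S,8E)-11-[5-(furan-3-ylmethyl)furan-3-yl]-4,9-dimethylundec-8-en-2-ynoyl chloride; 27 1,1-bis(trimethylsilyloxy)prop-1-ene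
Product: 30 (5Z)-5-[(2S,6E)-9-[5-(furan-3-ylmethyl)furan-3-yl]-2,7-dimethylnon-6-en-1-ylidene]-4-hydroxy-3-methylfuran-2(5H)-one, via trimethylsilyl β-keto ester 28 (not isolated), via β-keto acid 29 (not isolated)
Conditions: 27 (1.5 equiv), CH2Cl2, 0 → 25 °C; evaporate (removes Me3SiCl); MeCN, H2O (2 equiv), 0 °C; DBU (2.2 equiv), AgOAc (10 mol %), dark, 0 → 25 °C; aq citric acid work-up
Reagents that add atoms: none
Why: Proposed new method: the ketene bis-silyl acetal 27 should be C-acylated at the acyl carbon of ynoyl chloride 24 (addition–elimination with loss of Me3SiCl, C3–C4 bond), and after hydrolysis of the silyl ester and deprotonation by DBU the carboxylate oxygen of 29 should add to C5 of the AgOAc-activated C5≡C6 alkyne anti to silver, followed by protodeargentation at C6 (O1–C5 bond). The closest known reaction types are the acylation of ketene silyl acetals by acid chlorides to β-keto acids and the silver-catalysed carboxylative cyclisation of conjugated ynones under CO2, which runs through the same kind of β-keto carboxylate and closes it to a 5-ylidene tetronic acid, together with the silver-catalysed lactonisation of (Z)-2-en-4-ynoic acids. The one ring formed is closed in the 5-exo-dig mode by the oxygen nucleophile. No stereocentre is created; the Z geometry of C5=C6 is controlled by the anti-oxymetalation and the stereoretentive protonolysis of the vinyl–silver bond, and it is also the more stable isomer. The selectivity required is 5-exo attack at C5 over 6-endo (Michael-type) attack at C6, which would lead to a 4-hydroxy-2-pyranone; it should be secured by cyclising the enolate form, in which C4 is an enolate carbon that no longer polarises the alkyne toward C6 and in which charge repulsion turns the carboxylate cis to the alkyne. The C7 centre should survive because the C3–H between the two carbonyl groups is removed far more easily than the propargylic C7–H, and the furans and the C11=C12 olefin are inert to AgOAc and DBU.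

**Compound list**

1 | 3-bromofuran | Brc1ccoc1 | starting material
2 | 4-bromofuran-2-carbaldehyde | O=Cc1cc(Br)co1 | starting material
3 | furan-3-yllithium (not isolated) | [Li]c1ccoc1 | intermediate
4 | (4-bromofuran-2-yl)(furan-3-yl)methanol (racemic) | OC(c1ccoc1)c1cc(Br)co1 | intermediate
5 | 4-bromo-2-(furan-3-ylmethyl)furan | Brc1coc(Cc2ccoc2)c1 | intermediate
6 | (4-bromobut-1-yn-1-yl)trimethylsilane | C[Si](C)(C)C#CCCBr | starting material
7 | [4-(trimethylsilyl)but-3-yn-1-yl]zinc bromide (not isolated) | C[Si](C)(C)C#CCC[Zn]Br | intermediate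
8 | {4-[5-(furan-3-ylmethyl)furan-3-yl]but-1-yn-1-yl}trimethylsilane | C[Si](C)(C)C#CCCc1coc(Cc2ccoc2)c1 | intermediate
9 | 4-(but-3-yn-1-yl)-2-(furan-3-ylmethyl)furan | C#CCCc1coc(Cc2ccoc2)c1 | intermediate
10 | [(1E)-4-[5-(furan-3-ylmethyl)furan-3-yl]-2-methylbut-1-en-1-yl]dimethylalane (not isolated) | C[Al](C)/C=C(\C)CCc1coc(Cc2ccoc2)c1 | intermediate
11 | 2-(furan-3-ylmethyl)-4-[(3E)-4-iodo-3-methylbut-3-en-1-yl]furan | I/C=C(\C)CCc1coc(Cc2ccoc2)c1 | intermediate
12 | (R)-4-benzyl-3-propionyloxazolidin-2-one | CCC(=O)N1[C@H](Cc2ccccc2)COC1=O | starting material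
13 | sodium (Z)-enolate of 12 (not isolated) | C/C=C(\[O-])N1[C@H](Cc2ccccc2)COC1=O.[Na+] | intermediate
14 | (R)-4-benzyl-3-[(S)-2-methylpent-4-enoyl]oxazolidin-2-one | O=C([C@@H](C)CC=C)N1[C@H](Cc2ccccc2)COC1=O | intermediate
15 | (S)-2-methylpent-4-en-1-ol | OC[C@@H](C)CC=C | intermediate
16 | tert-butyldimethyl{[(2S)-2-methylpent-4-en-1-yl]oxy}silane | CC(C)(C)[Si](C)(C)OC[C@@H](C)CC=C | intermediate
17 | 9-[(4S)-5-(tert-butyldimethylsilyloxy)-4-methylpentyl]-9-borabicyclo[3.3.1]nonane (not isolated) | CC(C)(C)[Si](C)(C)OC[C@@H](C)CCCB1C2CCCC1CCC2 | intermediate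
18 | tert-butyl{[(2S,6E)-9-[5-(furan-3-ylmethyl)furan-3-yl]-2,7-dimethylnon-6-en-1-yl]oxy}dimethylsilane | CC(C)(C)[Si](C)(C)OC[C@@H](C)CCC/C=C(\C)CCc1coc(Cc2ccoc2)c1 | intermediate
19 | (2S,6E)-9-[5-(furan-3-ylmethyl)furan-3-yl]-2,7-dimethylnon-6-en-1-ol | OC[C@@H](C)CCC/C=C(\C)CCc1coc(Cc2ccoc2)c1 | intermediate
20 | (2S,6E)-9-[5-(furan-3-ylmethyl)furan-3-yl]-2,7-dimethylnon-6-enal | O=C[C@@H](C)CCC/C=C(\C)CCc1coc(Cc2ccoc2)c1 | intermediate
21 | 2-(furan-3-ylmethyl)-4-[(3E,8S)-3,8-dimethyldec-3-en-9-yn-1-yl]furan | C#C[C@@H](C)CCC/C=C(\C)CCc1coc(Cc2ccoc2)c1 | intermediate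
22 | lithium acetylide of 21 (not isolated) | [Li]C#C[C@@H](C)CCC/C=C(\C)CCc1coc(Cc2ccoc2)c1 | intermediate
23 | (4S,8E)-11-[5-(furan-3-ylmethyl)furan-3-yl]-4,9-dimethylundec-8-en-2-ynoic acid | OC(=O)C#C[C@@H](C)CCC/C=C(\C)CCc1coc(Cc2ccoc2)c1 | intermediate
24 | (4S,8E)-11-[5-(furan-3-ylmethyl)furan-3-yl]-4,9-dimethylundec-8-en-2-ynoyl chloride | ClC(=O)C#C[C@@H](C)CCC/C=C(\C)CCc1coc(Cc2ccoc2)c1 | intermediate
25 | trimethylsilyl propanoate | CCC(=O)O[Si](C)(C)C | starting material
26 | lithium enolate of 25 (not isolated) | CC=C([O-])O[Si](C)(C)C.[Li+] | intermediate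
27 | 1,1-bis(trimethylsilyloxy)prop-1-ene | CC=C(O[Si](C)(C)C)O[Si](C)(C)C | intermediate
28 | trimethylsilyl (6S,10E)-13-[5-(furan-3-ylmethyl)furan-3-yl]-2,6,11-trimethyl-3-oxotridec-10-en-4-ynoate (not isolated; C2 undefined) | CC(C(=O)O[Si](C)(C)C)C(=O)C#C[C@@H](C)CCC/C=C(\C)CCc1coc(Cc2ccoc2)c1 | intermediate
29 | (6S,10E)-13-[5-(furan-3-ylmethyl)furan-3-yl]-2,6,11-trimethyl-3-oxotridec-10-en-4-ynoic acid (not isolated; present as its DBU salt; C2 undefined) | CC(C(=O)O)C(=O)C#C[C@@H](C)CCC/C=C(\C)CCc1coc(Cc2ccoc2)c1 | intermediate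
30 | (5Z)-5-[(2S,6E)-9-[5-(furan-3-ylmethyl)furan-3-yl]-2,7-dimethylnon-6-en-1-ylidene]-4-hydroxy-3-methylfuran-2(5H)-one | CC1=C(O)/C(=C/[C@@H](C)CCC/C=C(\C)CCc2coc(Cc3ccoc3)c2)OC1=O | target

**Summary**

Total step count: 16. Longest linear sequence: 12 steps (steps 1–5, 9–14 and 16).

The three steps most likely to fail:

Step 16 (Proposed new method). The ring closure may run in the 6-endo sense at C6, the β-keto carboxylate may decarboxylate before it cyclises, or the uncatalysed C-acylation may be too slow. The fallback is a directed aldol condensation of a preformed tetronate; it sets out from aldehyde 20 and comes back at 30. Commercial 4-hydroxy-3-methylfuran-2(5H)-one would be O-methylated (dimethyl sulfate, K2CO3, acetone) to 4-methoxy-3-methylfuran-2(5H)-one F1. Deprotonation at C5 with LiN(iPr)2 in THF at −78 °C should give 5-lithio-4-methoxy-3-methylfuran-2(5H)-one F2, which adds to 20 to give the aldol adduct F3 as a mixture at the two new centres. Mesylation (MsCl, Et3N) to the methanesulfonate F4 and E1cB elimination with DBU should give the (Z)-5-ylidene methyl tetronate F5, the Z isomer being the more stable. O-Demethylation with LiSPr in DMF and acidification then gives 30.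

Step 3. Oxidative addition into the electron-rich bromofuran may be slow, so that protodezincation and homocoupling of the alkylzinc win. The fallback replaces the cross-coupling by polar chemistry; it sets out from 5 and comes back at 9, passing over 8. Bromine–lithium exchange (n-BuLi, THF, −78 °C) should give [5-(furan-3-ylmethyl)furan-3-yl]lithium F6. Opening of ethylene oxide in the presence of BF3·OEt2 at −78 °C gives 2-[5-(furan-3-ylmethyl)furan-3-yl]ethan-1-ol F7. Iodination (I2, PPh3, imidazole) gives 2-(furan-3-ylmethyl)-4-(2-iodoethyl)furan F8, and displacement with the lithium acetylide–ethylenediamine complex (LiC≡CH·H2NCH2CH2NH2) in DMSO gives 9.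

Step 2. The furyl-stabilised cation may alkylate a second furan ring (acid-induced oligomerisation) before hydride is delivered. The fallback avoids the cation; it sets out from 4 and comes back at 5. Oxidation with MnO2 in CH2Cl2 should give (4-bromofuran-2-yl)(furan-3-yl)methanone F9. Condensation with 4-methylbenzenesulfonohydrazide in EtOH gives the tosylhydrazone F10. Reduction with catecholborane in CHCl3 followed by NaOAc·3H2O at reflux (hydrazone deoxygenation with loss of N2 and sulfinate) gives 5 under non-acidic conditions.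

**Further compounds**

F1 | step 16 | 4-methoxy-3-methylfuran-2(5H)-one | COC1=C(C)C(=O)OC1
F2 | step 16 | 5-lithio-4-methoxy-3-methylfuran-2(5H)-one | COC1=C(C)C(=O)OC1[Li]
F3 | step 16 | 5-[(2S,6E)-9-[5-(furan-3-ylmethyl)furan-3-yl]-1-hydroxy-2,7-dimethylnon-6-en-1-yl]-4-methoxy-3-methylfuran-2(5H)-one | COC1=C(C)C(=O)OC1C(O)[C@@H](C)CCC/C=C(\C)CCc1coc(Cc2ccoc2)c1
F4 | step 16 | (2S,6E)-9-[5-(furan-3-ylmethyl)furan-3-yl]-1-(3-methoxy-4-methyl-5-oxo-2,5-dihydrofuran-2-yl)-2,7-dimethylnon-6-en-1-yl methanesulfonate | COC1=C(C)C(=O)OC1C(OS(C)(=O)=O)[C@@H](C)CCC/C=C(\C)CCc1coc(Cc2ccoc2)c1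
F5 | step 16 | (5Z)-5-[(2S,6E)-9-[5-(furan-3-ylmethyl)furan-3-yl]-2,7-dimethylnon-6-en-1-ylidene]-4-methoxy-3-methylfuran-2(5H)-one | COC1=C(C)C(=O)O/C1=C\[C@@H](C)CCC/C=C(\C)CCc1coc(Cc2ccoc2)c1
F6 | step 3 | [5-(furan-3-ylmethyl)furan-3-yl]lithium | [Li]c1coc(Cc2ccoc2)c1
F7 | step 3 | 2-[5-(furan-3-ylmethyl)furan-3-yl]ethan-1-ol | OCCc1coc(Cc2ccoc2)c1
F8 | step 3 | 2-(furan-3-ylmethyl)-4-(2-iodoethyl)furan | ICCc1coc(Cc2ccoc2)c1
F9 | step 2 | (4-bromofuran-2-yl)(furan-3-yl)methanone | O=C(c1ccoc1)c1cc(Br)co1
F10 | step 2 | N'-[(4-bromofuran-2-yl)(furan-3-yl)methylidene]-4-methylbenzenesulfonohydrazide | Cc1ccc(cc1)S(=O)(=O)NN=C(c1ccoc1)c1cc(Br)co1
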